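**Retrosynthetic overview**

1. The plan rests on ring A, the central 2,3-dihydrobenzofuran: its O1 sits on C7a ortho to the doubly benzylic C3 (a latent o-quinone methide carbon), and C2 is a lone benzylic carbon carrying only the 4-hydroxyphenyl group. O1–C2 and C2–C3 are cut together ([4+1]) to aryl sulfone 36 and a 4-(benzyloxy)benzyl sulfonium ylide.
2. 36 comes from salicylaldehyde 19 and the aryllithium of the finished, enantiopure ring-B dihydrobenzofuran 32 (C3–aryl bond), followed by sulfinic acid exchange.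
3. 19 comes from oxolane bromide 17. The oxolane is made from bis-sulfone 15 by two aryl-zinc substitutions (C2–aryl, C5–aryl); its C3/C4 centres come from an Ir/isothiourea allylic alkylation (C3–C4 bond).
4. Ring order: ring B (step 22) and the oxolane (steps 10–13) in separate branches, ring A last (step 29). Ring B is complete before the key step, because a late oxidative phenol/stilbene annulation would set its two centres without control and would oxidise the para-benzylic C3–H.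
5. All ten phenols travel as benzyl ethers and are freed by hydrogenolysis, so that no acid meets the finished skeleton, whose p-oxybenzylic cyclic ethers ionise easily.

Key step: step 29

Abbreviations in names: BP = 4-(benzyloxy)phenyl; DBP = 3,5-bis(benzyloxy)phenyl; THF unit = (2R,3S,4R,5S)-4-DBP-2,5-di-BP-oxolan-3-yl; ring-B unit = (2R,3R)-7-(benzyloxy)-2-BP-3-DBP-2,3-dihydro-1-benzofuran-5-yl.

Assumption 1: the antipodes of the Ir–phosphoramidite, of benzotetramisole (BTM) and of Rh2(PTAD)4 are those that give the configurations drawn; both antipodes of each are available and the sense is to be confirmed on the first run.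

Assumption 2: the (2S,5S)-thiolanium benzylide is taken to add with the facial sense it shows in aldehyde epoxidation, which here gives 2S at ring A; were the sense opposite, the salt from (2S,5S)-hexane-2,5-diol would take its place.

**Route**

Step 1
Reactants: 1 methyl 2-(3,5-dihydroxyphenyl)acetate
Product: 2 methyl 2-[3,5-bis(benzyloxy)phenyl]acetate
Conditions: BnBr (2.2 equiv), K2CO3, acetone, reflux
Reagents that add atoms: benzyl bromide, BrCc1ccccc1
Why: Williamson ether synthesis on both phenols; potassium carbonate in acetone does not enolise the aryl acetate.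

Step 2
Reactants: 2 methyl 2-[3,5-bis(benzyloxy)phenyl]acetate
Product: 3 methyl 2-[3,5-bis(benzyloxy)-2-bromophenyl]acetate
Conditions: NBS (1.0 equiv), MeCN, 0 °C
Reagents that add atoms: N-bromosuccinimide, O=C1CCC(=O)N1Br
Why: Electrophilic aromatic bromination takes the position beside the side chain that is para to one ether and ortho to the other, the usual site in 3,5-dialkoxybenzyl compounds, because the position between the two ethers is more crowded.

Step 3
Reactants: 3 methyl 2-[3,5-bis(benzyloxy)-2-bromophenyl]acetate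
Product: 4 2-[3,5-bis(benzyloxy)-2-bromophenyl]acetic acid
Conditions: LiOH, THF/MeOH/H2O, rt; then 1 M HCl
Reagents that add atoms: lithium hydroxide, [Li+].[OH-]
Why: Ester saponification.

Step 4
Reactants: 4 2-[3,5-bis(benzyloxy)-2-bromophenyl]acetic acid
Product: 5 pentafluorophenyl 2-[3,5-bis(benzyloxy)-2-bromophenyl]acetate
Conditions: C6F5OH, DCC, DMAP (cat.), CH2Cl2, 0 °C to rt
Reagents that add atoms: pentafluorophenol, Oc1c(F)c(F)c(F)c(F)c1F
Why: Carbodiimide (Steglich) esterification gives the aryl ester that is active enough to acylate an isothiourea in step 8.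

Step 5
Reactants: 6 3,5-bis(benzyloxy)benzaldehyde
Product: 7 ethyl (2E)-3-[3,5-bis(benzyloxy)phenyl]prop-2-enoate
Conditions: (EtO)2P(O)CH2CO2Et, NaH, THF, 0 °C to rt
Reagents that add atoms: triethyl phosphonoacetate, CCOC(=O)CP(=O)(OCC)OCC
Why: Horner–Wadsworth–Emmons olefination of an aromatic aldehyde with a stabilised phosphonate gives the E enoate.

Step 6
Reactants: 7 ethyl (2E)-3-[3,5-bis(benzyloxy)phenyl]prop-2-enoate
Product: 8 (2E)-3-[3,5-bis(benzyloxy)phenyl]prop-2-en-1-ol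
Conditions: DIBAL-H (2.2 equiv), CH2Cl2, −78 °C; Rochelle salt
Reagents that add atoms: none
Why: DIBAL-H reduces the conjugated ester in the 1,2 sense to the allylic alcohol without touching the alkene.

Step 7
Reactants: 8 (2E)-3-[3,5-bis(benzyloxy)phenyl]prop-2-en-1-ol
Product: 9 (2E)-3-[3,5-bis(benzyloxy)phenyl]prop-2-en-1-yl methyl carbonate
Conditions: ClCO2Me, pyridine, CH2Cl2, 0 °C
Reagents that add atoms: methyl chloroformate, COC(=O)Cl
Why: O-Acylation with a chloroformate gives the linear allylic carbonate that ionises on iridium.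

Step 8
Reactants: 5 pentafluorophenyl 2-[3,5-bis(benzyloxy)-2-bromophenyl]acetate; 9 (2E)-3-[3,5-bis(benzyloxy)phenyl]prop-2-en-1-yl methyl carbonate
Product: 10 pentafluorophenyl (2S,3R)-2-[3,5-bis(benzyloxy)-2-bromophenyl]-3-DBP-pent-4-enoate
Conditions: [Ir(cod)Cl]2 (2 mol%), cyclometalated BINOL bis(1-phenylethyl)amine phosphoramidite (4 mol%, antipode giving 3R), BTM (10 mol%, antipode giving 2S), THF, rt
Reagents that add atoms: none
Why: Dual-catalytic allylic alkylation (Tsuji–Trost type on iridium with a C1-ammonium enolate): the isothiourea is acylated by the pentafluorophenyl ester, its enolate attacks the aryl-bearing terminus of the iridium allyl and pentafluorophenoxide returns to release the product, the iridium ligand setting C3 (R) and the isothiourea setting C2 (S) independently, which gives the diastereomer whose two aryl groups end up cis on the oxolane.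

Step 9
Reactants: 10 pentafluorophenyl (2S,3R)-2-[3,5-bis(benzyloxy)-2-bromophenyl]-3-DBP-pent-4-enoate
Product: 11 (2S,3R)-2-[3,5-bis(benzyloxy)-2-bromophenyl]-3-DBP-pent-4-enoic acid
Conditions: LiOH (2.2 equiv), THF/H2O, 0 °C; then 1 M HCl
Reagents that add atoms: lithium hydroxide, [Li+].[OH-]
Why: Hydroxide attacks the very electrophilic pentafluorophenyl ester much faster than it removes the α-hydrogen, so the hydrolysis should leave C2 intact.

Step 10
Reactants: 11 (2S,3R)-2-[3,5-bis(benzyloxy)-2-bromophenyl]-3-DBP-pent-4-enoic acid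
Product: 13 (3S,4R)-3-[3,5-bis(benzyloxy)-2-bromophenyl]-4-DBP-5-methoxyoxolan-2-one (both C5 epimers), via hydroxylactone 12 (not isolated)
Conditions: O3, CH2Cl2, −78 °C (Sudan III end point); Me2S, −78 °C to rt; then MeOH, CSA (cat.), rt
Reagents that add atoms: ozone, [O-][O+]=O (oxygen of the hydroxyl group in 12); methanol, CO
Why: Ozonolysis (Criegee mechanism) cuts the vinyl group to the aldehyde, which the γ-carboxylic acid captures at once as the cyclic hydroxylactone so that neither aryl-bearing centre sits in an open enolisable chain, and acid-catalysed acetal exchange with methanol then gives the pseudo-ester; ozone is dosed to the indicator end point to spare the electron-rich rings.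

Step 11
Reactants: 13 (3S,4R)-3-[3,5-bis(benzyloxy)-2-bromophenyl]-4-DBP-5-methoxyoxolan-2-one
Product: 14 (3S,4R)-3-[3,5-bis(benzyloxy)-2-bromophenyl]-4-DBP-5-methoxyoxolan-2-ol (anomers)
Conditions: DIBAL-H (1.1 equiv), CH2Cl2, −78 °C; Rochelle salt
Reagents that add atoms: none
Why: At −78 °C the aluminium hemiacetal formed by one hydride transfer is stable, so the lactone stops at the lactol (partial reduction), and the methyl acetal is inert.

Step 12
Reactants: 14 (3S,4R)-3-[3,5-bis(benzyloxy)-2-bromophenyl]-4-DBP-5-methoxyoxolan-2-ol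
Product: 15 (3S,4R)-2,5-bis(benzenesulfonyl)-3-[3,5-bis(benzyloxy)-2-bromophenyl]-4-DBP-oxolane (anomers)
Conditions: PhSO2H (4 equiv), CaCl2, CH2Cl2, rt
Reagents that add atoms: benzenesulfinic acid, O=S(O)c1ccccc1
Why: Acid-catalysed acetal exchange through cyclic oxocarbenium ions, with sulfinate as S-nucleophile, converts both the lactol and the methyl acetal carbon into α-sulfonyl ethers while calcium chloride takes up water and methanol.

Step 13
Reactants: 15 (3S,4R)-2,5-bis(benzenesulfonyl)-3-[3,5-bis(benzyloxy)-2-bromophenyl]-4-DBP-oxolane; 16 [4-(benzyloxy)phenyl]magnesium bromide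
Product: 17 (2R,3S,4R,5S)-3-[3,5-bis(benzyloxy)-2-bromophenyl]-4-DBP-2,5-di-BP-oxolane
Conditions: 16 (5 equiv), ZnBr2 (2.5 equiv), THF, 0 °C to rt
Reagents that add atoms: none
Why: Substitution of 2-sulfonyl cyclic ethers by aryl zinc reagents: zinc-assisted loss of sulfinate gives the oxocarbenium ion at C2 and then at C5, and each is arylated on the face anti to the aryl group on the neighbouring carbon, which sets C2 (R) and C5 (S) trans to the cis pair C3/C4.

Step 14
Reactants: 17 (2R,3S,4R,5S)-3-[3,5-bis(benzyloxy)-2-bromophenyl]-4-DBP-2,5-di-BP-oxolane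
Product: 18 2,4-bis(benzyloxy)-6-(THF unit)benzaldehyde
Conditions: n-BuLi (1.1 equiv), THF, −78 °C; DMF, −78 to 0 °C; aq. NH4Cl
Reagents that add atoms: N,N-dimethylformamide, CN(C)C=O
Why: Bromine–lithium exchange is faster than any deprotonation at −78 °C and the aryllithium is formylated by DMF (Bouveault-type formylation).

Step 15
Reactants: 18 2,4-bis(benzyloxy)-6-(THF unit)benzaldehyde
Product: 19 4-(benzyloxy)-2-hydroxy-6-(THF unit)benzaldehyde
Conditions: MgBr2·OEt2 (3 equiv), toluene/Et2O, 60 °C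
Reagents that add atoms: none
Why: Magnesium is chelated between the formyl oxygen and the ortho ether oxygen and bromide removes that benzyl group by SN2, so only the ether next to the aldehyde is cleaved (chelation-controlled dealkylation).

Step 16
Reactants: 20 2,3-dihydroxybenzaldehyde
Product: 21 3-(benzyloxy)-2-hydroxybenzaldehyde
Conditions: NaH (2.2 equiv), BnBr (1.0 equiv), DMSO, rt
Reagents that add atoms: benzyl bromide, BrCc1ccccc1
Why: In the dianion the 3-phenoxide, which is not tied up with the formyl group, is the more nucleophilic oxygen, so one equivalent of benzyl bromide gives the 3-ether (Williamson).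

Step 17
Reactants: 21 3-(benzyloxy)-2-hydroxybenzaldehyde
Product: 22 3-(benzyloxy)-5-bromo-2-hydroxybenzaldehyde
Conditions: Br2 (1.05 equiv), NaOAc, AcOH, rt
Reagents that add atoms: bromine, BrBr
Why: Electrophilic aromatic bromination para to the free phenol, the only open position that it activates.

Step 18
Reactants: 22 3-(benzyloxy)-5-bromo-2-hydroxybenzaldehyde; 23 4-(benzyloxy)benzyl chloride
Product: 24 3-(benzyloxy)-2-{[4-(benzyloxy)phenyl]methoxy}-5-bromobenzaldehyde
Conditions: K2CO3, KI (cat.), DMF, 60 °C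
Reagents that add atoms: none
Why: Williamson ether synthesis with an activated benzylic chloride under iodide catalysis.

Step 19
Reactants: 24 3-(benzyloxy)-2-{[4-(benzyloxy)phenyl]methoxy}-5-bromobenzaldehyde; 25 1-bromo-3,5-bis(benzyloxy)benzene
Product: 27 [3-(benzyloxy)-2-{[4-(benzyloxy)phenyl]methoxy}-5-bromophenyl](DBP)methanol (racemic), via aryl Grignard 26 (not isolated)
Conditions: 25, Mg, THF, reflux; then 24, 0 °C
Reagents that add atoms: none
Why: Grignard addition to the aldehyde; the aryl bromide of 24 does not exchange with an aryl Grignard reagent, and the racemic carbinol centre is removed in step 20.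

Step 20
Reactants: 27 [3-(benzyloxy)-2-{[4-(benzyloxy)phenyl]methoxy}-5-bromophenyl](DBP)methanol
Product: 28 [3-(benzyloxy)-2-{[4-(benzyloxy)phenyl]methoxy}-5-bromophenyl](DBP)methanone
Conditions: MnO2 (excess), CH2Cl2, rt
Reagents that add atoms: none
Why: Manganese dioxide oxidises the doubly benzylic alcohol to the diaryl ketone.

Step 21
Reactants: 28 [3-(benzyloxy)-2-{[4-(benzyloxy)phenyl]methoxy}-5-bromophenyl](DBP)methanone
Product: 29 hydrazone of 28 (E/Z mixture)
Conditions: N2H4·H2O (excess), AcOH (cat.), EtOH, 80 °C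
Reagents that add atoms: hydrazine, NN
Why: Condensation of the hindered benzophenone with hydrazine gives the free hydrazone.

Step 22
Reactants: 29 hydrazone of 28
Product: 31 (2S,3R)-7-(benzyloxy)-5-bromo-2-BP-3-DBP-2,3-dihydro-1-benzofuran (cis), via diazo compound 30 (not isolated)
Conditions: MnO2, MeCN, 0 °C; then Rh2(PTAD)4 (1 mol%, antipode giving 3R), 0 °C to rt
Reagents that add atoms: none
Why: Dehydrogenation of the hydrazone gives the diaryldiazomethane, and the rhodium donor/donor carbene inserts into the benzylic ether C–H five atoms away (intramolecular 1,5 C–H insertion), which closes ring B as the cis isomer with C3 (R) and C2 fixed together by the chiral carboxylate ligands.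

Step 23
Reactants: 31 (2S,3R)-7-(benzyloxy)-5-bromo-2-BP-3-DBP-2,3-dihydro-1-benzofuran
Product: 32 (2R,3R)-7-(benzyloxy)-5-bromo-2-BP-3-DBP-2,3-dihydro-1-benzofuran (trans)
Conditions: BF3·OEt2 (0.2 equiv), CH2Cl2, −40 to 0 °C
Reagents that add atoms: none
Why: The Lewis acid opens the C2–O bond reversibly to the 4-(benzyloxy)benzyl cation and the phenol recloses (5-exo) to the more stable trans ring, so C2 is inverted while C3 is not touched (acid-mediated epimerisation).

Step 24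
Reactants: 32 (2R,3R)-7-(benzyloxy)-5-bromo-2-BP-3-DBP-2,3-dihydro-1-benzofuran; 19 4-(benzyloxy)-2-hydroxy-6-(THF unit)benzaldehyde
Product: 35 5-(benzyloxy)-2-[hydroxy(ring-B unit)methyl]-3-(THF unit)phenol (both carbinol epimers), via aryllithium 33 (not isolated), via lithium phenoxide 34 (not isolated)
Conditions: 19, LiHMDS (1.0 equiv), THF, −78 °C; 32, n-BuLi (1.05 equiv), THF, −78 °C; combine, −78 to −40 °C; aq. NH4Cl
Reagents that add atoms: none
Why: Aryllithium addition to the aldehyde, whose phenol is masked as the lithium phenoxide; the carbinol centre forms as a mixture, which is of no consequence because this carbon becomes trigonal in step 29.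

Step 25
Reactants: 35 5-(benzyloxy)-2-[hydroxy(ring-B unit)methyl]-3-(THF unit)phenol
Product: 36 5-(benzyloxy)-2-[(4-methylbenzenesulfonyl)(ring-B unit)methyl]-3-(THF unit)phenol (both epimers at the sulfone carbon)
Conditions: p-TolSO2H (3 equiv), 4 Å MS, CH2Cl2, 0 °C; aq. NaHCO3
Reagents that add atoms: 4-methylbenzenesulfinic acid, Cc1ccc(cc1)S(=O)O
Why: SN1 substitution: the doubly benzylic carbinol flanked by the ortho hydroxyl ionises under the mild acid and sulfinate is bound through sulfur to give the sulfone, either epimer of which serves.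

Step 26
Reactants: 37 (2R,5R)-hexane-2,5-diol
Product: 38 (2R,5R)-hexane-2,5-diyl dimethanesulfonate
Conditions: MsCl, Et3N, CH2Cl2, 0 °C
Reagents that add atoms: methanesulfonyl chloride, CS(=O)(=O)Cl
Why: Sulfonylation of both alcohols with retention.

Step 27
Reactants: 38 (2R,5R)-hexane-2,5-diyl dimethanesulfonate
Product: 39 (2S,5S)-2,5-dimethylthiolane
Conditions: Na2S·9H2O, DMSO, rt to 50 °C
Reagents that add atoms: sodium sulfide, [Na+].[Na+].[S-2]
Why: Double SN2 displacement by sulfide, with inversion at each carbon, turns the (2R,5R) diol derivative into the C2-symmetric (2S,5S) thiolane.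

Step 28
Reactants: 39 (2S,5S)-2,5-dimethylthiolane; 23 4-(benzyloxy)benzyl chloride
Product: 40 (2S,5S)-1-{[4-(benzyloxy)phenyl]methyl}-2,5-dimethylthiolan-1-ium tetrafluoroborate
Conditions: AgBF4, CH2Cl2, 0 °C to rt, dark
Reagents that add atoms: silver tetrafluoroborate, [Ag+].F[B-](F)(F)F
Why: Silver-assisted S-alkylation by the benzylic chloride; the tetrafluoroborate counter-ion cannot dealkylate the salt, and the C2 symmetry of the sulfide means only one sulfonium salt can form.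

Step 29
Reactants: 36 5-(benzyloxy)-2-[(4-methylbenzenesulfonyl)(ring-B unit)methyl]-3-(THF unit)phenol; 40 (2S,5S)-1-{[4-(benzyloxy)phenyl]methyl}-2,5-dimethylthiolan-1-ium tetrafluoroborate
Product: 44 (2S,3S)-6-(benzyloxy)-2-BP-3-(ring-B unit)-4-(THF unit)-2,3-dihydro-1-benzofuran, via sulfonium ylide 41 (not isolated), via o-quinone methide 42 (not isolated), via betaine 43 (not isolated)
Conditions: 40 (1.5 equiv), Cs2CO3 (4 equiv), MeCN/CH2Cl2 1:1, 0 °C to rt
Reagents that add atoms: none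
Why: Carbonate deprotonates the phenol of 36, toluenesulfinate leaves (E1cB) to give o-quinone methide 42, and the thiolanium benzylide 41 adds through its carbanion to the exocyclic methide carbon (1,4-addition that restores the arene, forming C2–C3) to give betaine 43, whose phenoxide displaces the thiolane at the 4-(benzyloxy)benzylic carbon (5-exo-tet with inversion, forming O1–C2 and closing ring A). The closest known reaction is the [4+1] annulation of o-quinone methides released from 2-(tosylalkyl)phenols with sulfonium ylides to trans-2,3-disubstituted dihydrobenzofurans, taken together with the epoxidations and aziridinations of C2-symmetric thiolanium benzylides. C2 is controlled by the ylide: the (2S,5S)-thiolane leaves one face of the benzylide carbon open, and the inversion in the ring closure turns that into 2S. C3 is set in the same C–C bond formation by the anti approach (the two aryl groups apart) that leads to the trans ring. The step needs one face of the methide carbon relative to the oxolane on C4; the oxolane centre next to ring A puts its hydrogen in the ring plane towards the methide hydrogen (allylic strain), which leaves both faces open and gives little bias of its own, so the chiral sulfide is what secures the face. Because every other centre is already fixed, a wrong-face product would be a diastereomer that chromatography removes.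

Step 30
Reactants: 44 decabenzyl derivative of the target
Product: 45 target
Conditions: H2 (1 atm), 10% Pd/C, EtOAc/MeOH, rt
Reagents that add atoms: none
Why: Hydrogenolysis of the ten aryl benzyl ethers on palladium under neutral conditions; the cyclic benzylic C–O bonds of the oxolane and the two dihydrofurans are secondary and hindered and are cleaved far more slowly, and no acid or base is present that could epimerise them.

**Compound list**

1 | methyl 2-(3,5-dihydroxyphenyl)acetate | COC(=O)Cc1cc(O)cc(O)c1 | starting material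
2 | methyl 2-[3,5-bis(benzyloxy)phenyl]acetate | COC(=O)Cc1cc(OCc2ccccc2)cc(OCc2ccccc2)c1 | intermediate
3 | methyl 2-[3,5-bis(benzyloxy)-2-bromophenyl]acetate | COC(=O)Cc1cc(OCc2ccccc2)cc(OCc2ccccc2)c1Br | intermediate
4 | 2-[3,5-bis(benzyloxy)-2-bromophenyl]acetic acid | OC(=O)Cc1cc(OCc2ccccc2)cc(OCc2ccccc2)c1Br | intermediate
5 | pentafluorophenyl 2-[3,5-bis(benzyloxy)-2-bromophenyl]acetate | O=C(Cc1cc(OCc2ccccc2)cc(OCc2ccccc2)c1Br)Oc1c(F)c(F)c(F)c(F)c1F | intermediate
6 | 3,5-bis(benzyloxy)benzaldehyde | O=Cc1cc(OCc2ccccc2)cc(OCc2ccccc2)c1 | starting material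
7 | ethyl (2E)-3-[3,5-bis(benzyloxy)phenyl]prop-2-enoate | CCOC(=O)/C=C/c1cc(OCc2ccccc2)cc(OCc2ccccc2)c1 | intermediate
8 | (2E)-3-[3,5-bis(benzyloxy)phenyl]prop-2-en-1-ol | OC/C=C/c1cc(OCc2ccccc2)cc(OCc2ccccc2)c1 | intermediate
9 | (2E)-3-[3,5-bis(benzyloxy)phenyl]prop-2-en-1-yl methyl carbonate | COC(=O)OC/C=C/c1cc(OCc2ccccc2)cc(OCc2ccccc2)c1 | intermediate
10 | pentafluorophenyl (2S,3R)-2-[3,5-bis(benzyloxy)-2-bromophenyl]-3-DBP-pent-4-enoate | Brc1c(OCc9ccccc9)cc(OCc9ccccc9)cc1[C@@H](C(=O)Oc2c(F)c(F)c(F)c(F)c2F)[C@H](c8cc(OCc9ccccc9)cc(OCc9ccccc9)c8)C=C | intermediate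
11 | (2S,3R)-2-[3,5-bis(benzyloxy)-2-bromophenyl]-3-DBP-pent-4-enoic acid | Brc1c(OCc9ccccc9)cc(OCc9ccccc9)cc1[C@@H](C(=O)O)[C@H](c8cc(OCc9ccccc9)cc(OCc9ccccc9)c8)C=C | intermediate
12 | (3S,4R)-3-[3,5-bis(benzyloxy)-2-bromophenyl]-4-DBP-5-hydroxyoxolan-2-one (aryl groups cis) | Brc1c(OCc9ccccc9)cc(OCc9ccccc9)cc1[C@H]2C(=O)OC(O)[C@H]2c8cc(OCc9ccccc9)cc(OCc9ccccc9)c8 | intermediate (not isolated)
13 | (3S,4R)-3-[3,5-bis(benzyloxy)-2-bromophenyl]-4-DBP-5-methoxyoxolan-2-one | Brc1c(OCc9ccccc9)cc(OCc9ccccc9)cc1[C@H]2C(=O)OC(OC)[C@H]2c8cc(OCc9ccccc9)cc(OCc9ccccc9)c8 | intermediate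
14 | (3S,4R)-3-[3,5-bis(benzyloxy)-2-bromophenyl]-4-DBP-5-methoxyoxolan-2-ol | Brc1c(OCc9ccccc9)cc(OCc9ccccc9)cc1[C@H]2C(O)OC(OC)[C@H]2c8cc(OCc9ccccc9)cc(OCc9ccccc9)c8 | intermediate
15 | (3S,4R)-2,5-bis(benzenesulfonyl)-3-[3,5-bis(benzyloxy)-2-bromophenyl]-4-DBP-oxolane | Brc1c(OCc9ccccc9)cc(OCc9ccccc9)cc1[C@H]2C(S(=O)(=O)c3ccccc3)OC(S(=O)(=O)c3ccccc3)[C@H]2c8cc(OCc9ccccc9)cc(OCc9ccccc9)c8 | intermediate
16 | [4-(benzyloxy)phenyl]magnesium bromide (THF solution) | Br[Mg]c1ccc(OCc2ccccc2)cc1 | starting material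
17 | (2R,3S,4R,5S)-3-[3,5-bis(benzyloxy)-2-bromophenyl]-4-DBP-2,5-di-BP-oxolane | Brc1c(OCc9ccccc9)cc(OCc9ccccc9)cc1[C@@H]2[C@H](c8cc(OCc9ccccc9)cc(OCc9ccccc9)c8)[C@@H](c7ccc(OCc9ccccc9)cc7)O[C@H]2c7ccc(OCc9ccccc9)cc7 | intermediate
18 | 2,4-bis(benzyloxy)-6-(THF unit)benzaldehyde | O=Cc1c(OCc9ccccc9)cc(OCc9ccccc9)cc1[C@@H]2[C@H](c8cc(OCc9ccccc9)cc(OCc9ccccc9)c8)[C@@H](c7ccc(OCc9ccccc9)cc7)O[C@H]2c7ccc(OCc9ccccc9)cc7 | intermediate
19 | 4-(benzyloxy)-2-hydroxy-6-(THF unit)benzaldehyde | O=Cc1c(O)cc(OCc9ccccc9)cc1[C@@H]2[C@H](c8cc(OCc9ccccc9)cc(OCc9ccccc9)c8)[C@@H](c7ccc(OCc9ccccc9)cc7)O[C@H]2c7ccc(OCc9ccccc9)cc7 | intermediate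
20 | 2,3-dihydroxybenzaldehyde | O=Cc1cccc(O)c1O | starting material
21 | 3-(benzyloxy)-2-hydroxybenzaldehyde | O=Cc1cccc(OCc2ccccc2)c1O | intermediate
22 | 3-(benzyloxy)-5-bromo-2-hydroxybenzaldehyde | O=Cc1cc(Br)cc(OCc2ccccc2)c1O | intermediate
23 | 4-(benzyloxy)benzyl chloride | ClCc1ccc(OCc2ccccc2)cc1 | starting material
24 | 3-(benzyloxy)-2-{[4-(benzyloxy)phenyl]methoxy}-5-bromobenzaldehyde | O=Cc1cc(Br)cc(OCc2ccccc2)c1OCc1ccc(OCc2ccccc2)cc1 | intermediate
25 | 1-bromo-3,5-bis(benzyloxy)benzene | Brc1cc(OCc2ccccc2)cc(OCc2ccccc2)c1 | starting material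
26 | [3,5-bis(benzyloxy)phenyl]magnesium bromide | Br[Mg]c1cc(OCc2ccccc2)cc(OCc2ccccc2)c1 | intermediate (not isolated)
27 | [3-(benzyloxy)-2-{[4-(benzyloxy)phenyl]methoxy}-5-bromophenyl](DBP)methanol, racemic | OC(c1cc(Br)cc(OCc2ccccc2)c1OCc1ccc(OCc2ccccc2)cc1)c1cc(OCc2ccccc2)cc(OCc2ccccc2)c1 | intermediate
28 | [3-(benzyloxy)-2-{[4-(benzyloxy)phenyl]methoxy}-5-bromophenyl](DBP)methanone | O=C(c1cc(Br)cc(OCc2ccccc2)c1OCc1ccc(OCc2ccccc2)cc1)c1cc(OCc2ccccc2)cc(OCc2ccccc2)c1 | intermediate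
29 | hydrazone of 28 | NN=C(c1cc(Br)cc(OCc2ccccc2)c1OCc1ccc(OCc2ccccc2)cc1)c1cc(OCc2ccccc2)cc(OCc2ccccc2)c1 | intermediate
30 | 1-(benzyloxy)-2-{[4-(benzyloxy)phenyl]methoxy}-5-bromo-3-[diazo(DBP)methyl]benzene | [N-]=[N+]=C(c1cc(Br)cc(OCc2ccccc2)c1OCc1ccc(OCc2ccccc2)cc1)c1cc(OCc2ccccc2)cc(OCc2ccccc2)c1 | intermediate (not isolated)
31 | (2S,3R)-7-(benzyloxy)-5-bromo-2-BP-3-DBP-2,3-dihydro-1-benzofuran (cis) | Brc1cc(OCc9ccccc9)c2c(c1)[C@@H](c8cc(OCc9ccccc9)cc(OCc9ccccc9)c8)[C@@H](c7ccc(OCc9ccccc9)cc7)O2 | intermediate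
32 | (2R,3R)-7-(benzyloxy)-5-bromo-2-BP-3-DBP-2,3-dihydro-1-benzofuran (trans) | Brc1cc(OCc9ccccc9)c2c(c1)[C@@H](c8cc(OCc9ccccc9)cc(OCc9ccccc9)c8)[C@H](c7ccc(OCc9ccccc9)cc7)O2 | intermediate
33 | 5-lithio derivative of 32 | [Li]c1cc(OCc9ccccc9)c2c(c1)[C@@H](c8cc(OCc9ccccc9)cc(OCc9ccccc9)c8)[C@H](c7ccc(OCc9ccccc9)cc7)O2 | intermediate (not isolated)
34 | lithium phenoxide of 19 | [Li+].[O-]c1cc(OCc9ccccc9)cc([C@@H]2[C@H](c8cc(OCc9ccccc9)cc(OCc9ccccc9)c8)[C@@H](c7ccc(OCc9ccccc9)cc7)O[C@H]2c7ccc(OCc9ccccc9)cc7)c1C=O | intermediate (not isolated)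
35 | 5-(benzyloxy)-2-[hydroxy(ring-B unit)methyl]-3-(THF unit)phenol, both carbinol epimers | Oc1cc(OCc9ccccc9)cc([C@@H]2[C@H](c8cc(OCc9ccccc9)cc(OCc9ccccc9)c8)[C@@H](c7ccc(OCc9ccccc9)cc7)O[C@H]2c7ccc(OCc9ccccc9)cc7)c1C(O)c2cc(OCc9ccccc9)c3c(c2)[C@@H](c8cc(OCc9ccccc9)cc(OCc9ccccc9)c8)[C@H](c7ccc(OCc9ccccc9)cc7)O3 | intermediate
36 | 5-(benzyloxy)-2-[(4-methylbenzenesulfonyl)(ring-B unit)methyl]-3-(THF unit)phenol, both epimers at the sulfone carbon | Oc1cc(OCc9ccccc9)cc([C@@H]2[C@H](c8cc(OCc9ccccc9)cc(OCc9ccccc9)c8)[C@@H](c7ccc(OCc9ccccc9)cc7)O[C@H]2c7ccc(OCc9ccccc9)cc7)c1C(S(=O)(=O)c4ccc(C)cc4)c2cc(OCc9ccccc9)c3c(c2)[C@@H](c8cc(OCc9ccccc9)cc(OCc9ccccc9)c8)[C@H](c7ccc(OCc9ccccc9)cc7)O3 | intermediate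
37 | (2R,5R)-hexane-2,5-diol | C[C@@H](O)CC[C@@H](C)O | starting material
38 | (2R,5R)-hexane-2,5-diyl dimethanesulfonate | C[C@@H](OS(C)(=O)=O)CC[C@@H](C)OS(C)(=O)=O | intermediate
39 | (2S,5S)-2,5-dimethylthiolane | C[C@H]1CC[C@H](C)S1 | intermediate
40 | (2S,5S)-1-{[4-(benzyloxy)phenyl]methyl}-2,5-dimethylthiolan-1-ium tetrafluoroborate | C[C@H]1CC[C@H](C)[S+]1Cc1ccc(OCc2ccccc2)cc1.F[B-](F)(F)F | intermediate
41 | (2S,5S)-2,5-dimethylthiolanium [4-(benzyloxy)phenyl]methylide | C[C@H]1CC[C@H](C)[S+]1[CH-]c1ccc(OCc2ccccc2)cc1 | intermediate (not isolated)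
42 | 3-(benzyloxy)-6-[(ring-B unit)methylidene]-5-(THF unit)cyclohexa-2,4-dien-1-one (aryl of the methide on the carbonyl side) | O=C1C=C(OCc9ccccc9)C=C([C@@H]2[C@H](c8cc(OCc9ccccc9)cc(OCc9ccccc9)c8)[C@@H](c7ccc(OCc9ccccc9)cc7)O[C@H]2c7ccc(OCc9ccccc9)cc7)C1=Cc2cc(OCc9ccccc9)c3c(c2)[C@@H](c8cc(OCc9ccccc9)cc(OCc9ccccc9)c8)[C@H](c7ccc(OCc9ccccc9)cc7)O3 | intermediate (not isolated)
43 | betaine: phenoxide of ring A with the (S)-CH(ring-B unit)–(R)-CH(BP)–thiolanium chain on the carbon ortho to it | C[C@H]1CC[C@H](C)[S+]1[C@@H](c7ccc(OCc9ccccc9)cc7)[C@@H](c2cc(OCc9ccccc9)c3c(c2)[C@@H](c8cc(OCc9ccccc9)cc(OCc9ccccc9)c8)[C@H](c7ccc(OCc9ccccc9)cc7)O3)c1c([O-])cc(OCc9ccccc9)cc1[C@@H]2[C@H](c8cc(OCc9ccccc9)cc(OCc9ccccc9)c8)[C@@H](c7ccc(OCc9ccccc9)cc7)O[C@H]2c7ccc(OCc9ccccc9)cc7 | intermediate (not isolated)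
44 | (2S,3S)-6-(benzyloxy)-2-BP-3-(ring-B unit)-4-(THF unit)-2,3-dihydro-1-benzofuran | O(Cc9ccccc9)c1ccc([C@H]2Oc3cc(OCc9ccccc9)cc([C@@H]4[C@H](c5cc(OCc9ccccc9)cc(OCc9ccccc9)c5)[C@@H](c5ccc(OCc9ccccc9)cc5)O[C@H]4c4ccc(OCc9ccccc9)cc4)c3[C@@H]2c2cc(OCc9ccccc9)c3c(c2)[C@@H](c2cc(OCc9ccccc9)cc(OCc9ccccc9)c2)[C@H](c2ccc(OCc9ccccc9)cc2)O3)cc1 | intermediate
45 | (2S,3S)-4-[(2R,3S,4R,5S)-4-(3,5-dihydroxyphenyl)-2,5-bis(4-hydroxyphenyl)oxolan-3-yl]-3-[(2R,3R)-3-(3,5-dihydroxyphenyl)-7-hydroxy-2-(4-hydroxyphenyl)-2,3-dihydro-1-benzofuran-5-yl]-2-(4-hydroxyphenyl)-2,3-dihydro-1-benzofuran-6-ol | Oc1ccc([C@H]2Oc3cc(O)cc([C@@H]4[C@H](c5cc(O)cc(O)c5)[C@@H](c5ccc(O)cc5)O[C@H]4c4ccc(O)cc4)c3[C@@H]2c2cc(O)c3c(c2)[C@@H](c2cc(O)cc(O)c2)[C@H](c2ccc(O)cc2)O3)cc1 | target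

**Step count and risks**

Total steps: 30. Longest linear sequence: 16 (steps 1–4, 8–15, 24, 25, 29, 30).

Steps most likely to fail:

1. Step 29. The addition may show poor facial selectivity at the methide carbon if the chiral ylide and the small bias of the oxolane are mismatched. The benzylic sulfonium salt may be consumed by phenoxide or sulfinate (transfer of the 4-(benzyloxy)benzyl group). The ylide may add too slowly to the crowded methide, which then reacts with itself. Fallback, setting out from 35 and coming back at 44, with the ring closed by a catalyst-controlled carbene C–H insertion instead: the phenol of 35 is alkylated with 23 (K2CO3, DMF) to give the 4-(benzyloxy)benzyl ether F1. The benzhydrol is oxidised with MnO2 to the diaryl ketone F2, and hydrazine gives the hydrazone F3. MnO2 then forms the diaryldiazomethane F4 in the flask, and a chiral Rh(II) carboxylate (the antipode that sets 3S) inserts the carbene into the ether C–H to give the cis-dihydrobenzofuran F5. Its C2 is turned over with a catalytic amount of BF3·OEt2 at −40 °C, as in step 23, to give 44; the aryl ether C2–O of ring A ionises more readily than the dialkyl ether bonds of the oxolane.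

2. Step 13. The oxocarbenium ions carry an aryl group on the neighbouring carbon and may lose a proton instead of being arylated, giving dihydrofuran and then 3,4-diarylfuran with loss of C3/C4. The second substitution may stall, or the aryl group may be delivered to the wrong face. Fallback, setting out from 11 and coming back at 17, with carbonyl additions and a cyclodehydration in place of the sulfone substitutions: ozonolysis of 11 with the dimethyl sulfide work-up alone gives 12, which is isolated. An excess of 16 adds to its open aldehyde form and acidification closes the 5-aryl lactone F6 (both C5 epimers). DIBAL-H reduces it to the lactol F7, and a second excess of 16 opens the lactol to the 1,4-diol F8. A catalytic amount of camphorsulfonic acid in CH2Cl2 at 0 °C closes the oxolane through the 4-(benzyloxy)benzylic cations, which let both C–O centres settle in the isomer with each aryl group trans to its neighbour, 17.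

3. Step 25. Under the acid the sulfone can ionise again, and the benzhydryl cation may be captured by the nearby 3,5-bis(benzyloxy)phenyl ring of the oxolane (Friedel–Crafts closure of a seven-membered ring) instead of by sulfinate. The p-oxybenzylic cyclic ethers may also ionise. Fallback, setting out from 35 and coming back at 44 without any acid (it replaces steps 25 and 29): the phenol of 35 is converted with Boc2O and catalytic DMAP into the aryl tert-butyl carbonate F9. KHMDS (2.2 equiv) in THF at −78 °C, with salt 40 present, deprotonates the benzhydrol, and the carbonate group migrates to the benzylic oxygen to give the phenoxide F10. F10 loses tert-butyl carbonate to form the same o-quinone methide 42, and the ylide 41 made by the second equivalent of base carries it on to 44 as in step 29.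

Further compounds
F1 | step 29 | 4-(benzyloxy)benzyl ether of the phenol of 35 | O(Cc7ccc(OCc9ccccc9)cc7)c1cc(OCc9ccccc9)cc([C@@H]2[C@H](c8cc(OCc9ccccc9)cc(OCc9ccccc9)c8)[C@@H](c7ccc(OCc9ccccc9)cc7)O[C@H]2c7ccc(OCc9ccccc9)cc7)c1C(O)c2cc(OCc9ccccc9)c3c(c2)[C@@H](c8cc(OCc9ccccc9)cc(OCc9ccccc9)c8)[C@H](c7ccc(OCc9ccccc9)cc7)O3
F2 | step 29 | diaryl ketone from F1 | O(Cc7ccc(OCc9ccccc9)cc7)c1cc(OCc9ccccc9)cc([C@@H]2[C@H](c8cc(OCc9ccccc9)cc(OCc9ccccc9)c8)[C@@H](c7ccc(OCc9ccccc9)cc7)O[C@H]2c7ccc(OCc9ccccc9)cc7)c1C(=O)c2cc(OCc9ccccc9)c3c(c2)[C@@H](c8cc(OCc9ccccc9)cc(OCc9ccccc9)c8)[C@H](c7ccc(OCc9ccccc9)cc7)O3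
F3 | step 29 | hydrazone of F2 | O(Cc7ccc(OCc9ccccc9)cc7)c1cc(OCc9ccccc9)cc([C@@H]2[C@H](c8cc(OCc9ccccc9)cc(OCc9ccccc9)c8)[C@@H](c7ccc(OCc9ccccc9)cc7)O[C@H]2c7ccc(OCc9ccccc9)cc7)c1C(=NN)c2cc(OCc9ccccc9)c3c(c2)[C@@H](c8cc(OCc9ccccc9)cc(OCc9ccccc9)c8)[C@H](c7ccc(OCc9ccccc9)cc7)O3
F4 | step 29 | diaryldiazomethane from F3 | O(Cc7ccc(OCc9ccccc9)cc7)c1cc(OCc9ccccc9)cc([C@@H]2[C@H](c8cc(OCc9ccccc9)cc(OCc9ccccc9)c8)[C@@H](c7ccc(OCc9ccccc9)cc7)O[C@H]2c7ccc(OCc9ccccc9)cc7)c1C(=[N+]=[N-])c2cc(OCc9ccccc9)c3c(c2)[C@@H](c8cc(OCc9ccccc9)cc(OCc9ccccc9)c8)[C@H](c7ccc(OCc9ccccc9)cc7)O3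
F5 | step 29 | C2 epimer of 44, cis ring A (2R,3S) | O(Cc9ccccc9)c1ccc([C@@H]2Oc3cc(OCc9ccccc9)cc([C@@H]4[C@H](c5cc(OCc9ccccc9)cc(OCc9ccccc9)c5)[C@@H](c5ccc(OCc9ccccc9)cc5)O[C@H]4c4ccc(OCc9ccccc9)cc4)c3[C@@H]2c2cc(OCc9ccccc9)c3c(c2)[C@@H](c2cc(OCc9ccccc9)cc(OCc9ccccc9)c2)[C@H](c2ccc(OCc9ccccc9)cc2)O3)cc1
F6 | step 13 | (3S,4R)-3-[3,5-bis(benzyloxy)-2-bromophenyl]-4-DBP-5-BP-oxolan-2-one, both C5 epimers | Brc1c(OCc9ccccc9)cc(OCc9ccccc9)cc1[C@H]2C(=O)OC(c7ccc(OCc9ccccc9)cc7)[C@H]2c8cc(OCc9ccccc9)cc(OCc9ccccc9)c8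
F7 | step 13 | (3S,4R)-3-[3,5-bis(benzyloxy)-2-bromophenyl]-4-DBP-5-BP-oxolan-2-ol | Brc1c(OCc9ccccc9)cc(OCc9ccccc9)cc1[C@H]2C(O)OC(c7ccc(OCc9ccccc9)cc7)[C@H]2c8cc(OCc9ccccc9)cc(OCc9ccccc9)c8
F8 | step 13 | (2S,3R)-2-[3,5-bis(benzyloxy)-2-bromophenyl]-3-DBP-1,4-di-BP-butane-1,4-diol, carbinol epimers | Brc1c(OCc9ccccc9)cc(OCc9ccccc9)cc1[C@@H](C(O)c7ccc(OCc9ccccc9)cc7)[C@H](c8cc(OCc9ccccc9)cc(OCc9ccccc9)c8)C(O)c7ccc(OCc9ccccc9)cc7
F9 | step 25 | aryl tert-butyl carbonate of the phenol of 35 | CC(C)(C)OC(=O)Oc1cc(OCc9ccccc9)cc([C@@H]2[C@H](c8cc(OCc9ccccc9)cc(OCc9ccccc9)c8)[C@@H](c7ccc(OCc9ccccc9)cc7)O[C@H]2c7ccc(OCc9ccccc9)cc7)c1C(O)c2cc(OCc9ccccc9)c3c(c2)[C@@H](c8cc(OCc9ccccc9)cc(OCc9ccccc9)c8)[C@H](c7ccc(OCc9ccccc9)cc7)O3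
F10 | step 25 | potassium phenoxide with the tert-butyl carbonate on the benzylic oxygen | [K+].[O-]c1cc(OCc9ccccc9)cc([C@@H]2[C@H](c8cc(OCc9ccccc9)cc(OCc9ccccc9)c8)[C@@H](c7ccc(OCc9ccccc9)cc7)O[C@H]2c7ccc(OCc9ccccc9)cc7)c1C(OC(=O)OC(C)(C)C)c2cc(OCc9ccccc9)c3c(c2)[C@@H](c8cc(OCc9ccccc9)cc(OCc9ccccc9)c8)[C@H](c7ccc(OCc9ccccc9)cc7)O3
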